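Ring A (C3a–C4–C5–C6=C7–C7a) carries its carboxyl group on the quaternary C4 beside the fusion carbon C3a, so it is drawn from a cycloheptenone whose carbonyl carbon sits between C3a and C4 and whose C4 holds an axial bromide. One alkoxide treatment closes C3a–C4 through a cyclopropanone, pushes the old carbonyl carbon out of the ring as the C4 ester, inverts C4 and sets the trans fusion at C3a. The precursor, a trans-fused bromo-hydroazulenone with C2 masked as a silyl ether, arises from an intramolecular (4+3) cycloaddition of a bromo-oxyallyl cation onto an all-E triene assembled by aldol and olefination steps.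

Key step: step 13

Assumption: atoms carry the target numbering in every explanation (ring B C1–C3, fusion C3a/C7a, ring A C4–C7, carboxyl carbon C8); C2 is carried as a tert-butyldimethylsilyl-protected carbinol and the ester as its 2-(trimethylsilyl)ethyl ester, spectator choices that leave the ring-contracting bond formation unchanged, and (S)-4-methyldihydrofuran-2(3H)-one is taken as purchasable.

Step 1
Reactants: 1 (R)-4-benzyloxazolidin-2-one; 2 butanoyl chloride
Product: 3 (R)-4-benzyl-3-butanoyloxazolidin-2-one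
Conditions: n-BuLi, THF, −78 °C; then 2, −78 → 0 °C
Reagents that add atoms: none
Why: N-Acylation of the lithium salt of the oxazolidinone by the acid chloride is fast and clean at low temperature and forms no stereocenter.

Step 2
Reactants: 4 (S)-4-methyldihydrofuran-2(3H)-one
Product: 5 (S)-4-hydroxy-N-methoxy-N,3-dimethylbutanamide
Conditions: MeNH(OMe)·HCl, AlMe3, CH2Cl2, 0 °C → rt
Reagents that add atoms: N,O-dimethylhydroxylamine hydrochloride, CNOC.Cl
Why: Aminolysis of the lactone by the aluminium amide made from AlMe3 and the hydroxylamine salt (Weinreb amide formation) opens the ring at the acyl carbon and leaves the methyl-bearing stereocenter, the future C3, untouched.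

Step 3
Reactants: 5 (S)-4-hydroxy-N-methoxy-N,3-dimethylbutanamide
Product: 6 (S)-N-methoxy-N,3-dimethyl-4-oxobutanamide
Conditions: Dess–Martin periodinane, NaHCO3, CH2Cl2, 0 °C → rt
Reagents that add atoms: none
Why: Dess–Martin oxidation converts the primary alcohol into the aldehyde under buffered, non-basic conditions, so the α-methyl stereocenter is not epimerised and the hydroxy amide is used before it can relactonise.

Step 4
Reactants: 3 (R)-4-benzyl-3-butanoyloxazolidin-2-one; 6 (S)-N-methoxy-N,3-dimethyl-4-oxobutanamide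
Product: 8 (R)-4-benzyl-3-[(2R,3S,4S)-2-ethyl-3-hydroxy-6-[methoxy(methyl)amino]-4-methyl-6-oxohexanoyl]oxazolidin-2-one, via boron enolate 7 (not isolated)
Conditions: Bu2BOTf, i-Pr2NEt, CH2Cl2, 0 °C; then 6, −78 → 0 °C; H2O2, MeOH, pH 7 buffer
Reagents that add atoms: none
Why: Evans syn-aldol reaction, in which the (Z)-boron enolate 7 reacts through a Zimmerman–Traxler chair whose enolate face is fixed by the (R)-benzyl auxiliary, giving the C1/C2 syn pair, while the anti-Felkin preference of a (Z)-enolate toward the (S)-α-methyl aldehyde is matched and gives C2/C3 anti.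

Step 5
Reactants: 8 (R)-4-benzyl-3-[(2R,3S,4S)-2-ethyl-3-hydroxy-6-[methoxy(methyl)amino]-4-methyl-6-oxohexanoyl]oxazolidin-2-one
Product: 9 (R)-4-benzyl-3-[(2R,3S,4S)-3-[(tert-butyldimethylsilyl)oxy]-2-ethyl-6-[methoxy(methyl)amino]-4-methyl-6-oxohexanoyl]oxazolidin-2-one
Conditions: t-BuMe2SiOTf, 2,6-lutidine, CH2Cl2, −78 → 0 °C
Reagents that add atoms: tert-butyldimethylsilyl trifluoromethanesulfonate, CC(C)(C)[Si](C)(C)OS(=O)(=O)C(F)(F)F
Why: Silylation of the hindered secondary alcohol with a silyl triflate and a hindered pyridine base is reliable and blocks retro-aldol cleavage and any later capture of cationic or acyl intermediates by the C2 oxygen.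

Step 6
Reactants: 9 (R)-4-benzyl-3-[(2R,3S,4S)-3-[(tert-butyldimethylsilyl)oxy]-2-ethyl-6-[methoxy(methyl)amino]-4-methyl-6-oxohexanoyl]oxazolidin-2-one
Product: 10 (3S,4S,5S)-4-[(tert-butyldimethylsilyl)oxy]-5-(hydroxymethyl)-N-methoxy-N,3-dimethylheptanamide
Conditions: NaBH4, THF–H2O (4:1), 0 °C → rt
Reagents that add atoms: none
Why: Borohydride reduction of the activated exocyclic imide carbonyl releases the auxiliary and gives the primary alcohol, while the less electrophilic Weinreb amide and the silyl ether are not attacked by NaBH4.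

Step 7
Reactants: 10 (3S,4S,5S)-4-[(tert-butyldimethylsilyl)oxy]-5-(hydroxymethyl)-N-methoxy-N,3-dimethylheptanamide
Product: 11 (3S,4S,5R)-4-[(tert-butyldimethylsilyl)oxy]-5-formyl-N-methoxy-N,3-dimethylheptanamide
Conditions: Dess–Martin periodinane, NaHCO3, CH2Cl2, 0 °C → rt
Reagents that add atoms: none
Why: Dess–Martin oxidation gives the α-branched aldehyde without base, so the C1 stereocenter next to the new carbonyl group keeps its configuration.

Step 8
Reactants: 11 (3S,4S,5R)-4-[(tert-butyldimethylsilyl)oxy]-5-formyl-N-methoxy-N,3-dimethylheptanamide; 12 2-(triphenyl-λ5-phosphanylidene)butanal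
Product: 13 (3S,4S,5S,6E)-4-[(tert-butyldimethylsilyl)oxy]-5,7-diethyl-N-methoxy-N,3-dimethyl-8-oxooct-6-enamide
Conditions: toluene, 90 °C
Reagents that add atoms: none
Why: Wittig olefination with a formyl-stabilised ylide gives the (E)-trisubstituted enal, placing C1 trans to the formyl carbon across the new C7a=C7 bond, and the neutral conditions leave the allylic stereocenter alone.

Step 9
Reactants: 13 (3S,4S,5S,6E)-4-[(tert-butyldimethylsilyl)oxy]-5,7-diethyl-N-methoxy-N,3-dimethyl-8-oxooct-6-enamide; 12 2-(triphenyl-λ5-phosphanylidene)butanal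
Product: 14 (3S,4S,5S,6E,8E)-4-[(tert-butyldimethylsilyl)oxy]-5,7,9-triethyl-N-methoxy-N,3-dimethyl-10-oxodeca-6,8-dienamide
Conditions: toluene, 110 °C
Reagents that add atoms: none
Why: A second Wittig olefination with the same stabilised ylide extends the enal to the (E,E)-dienal, the new C5=C6 bond forming with the formyl group trans to C7 as stabilised ylides do.

Step 10
Reactants: 14 (3S,4S,5S,6E,8E)-4-[(tert-butyldimethylsilyl)oxy]-5,7,9-triethyl-N-methoxy-N,3-dimethyl-10-oxodeca-6,8-dienamide; 15 diethyl benzylphosphonate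
Product: 16 (3S,4S,5S,6E,8E,10E)-4-[(tert-butyldimethylsilyl)oxy]-5,7,9-triethyl-N-methoxy-N,3-dimethyl-11-phenylundeca-6,8,10-trienamide
Conditions: LiN(SiMe3)2, THF, −78 °C; then 14, −78 °C → rt
Reagents that add atoms: none
Why: Horner–Wadsworth–Emmons olefination with the benzylphosphonate anion gives the (E)-styryl double bond and attacks the aldehyde far faster than the Weinreb amide.

Step 11
Reactants: 16 (3S,4S,5S,6E,8E,10E)-4-[(tert-butyldimethylsilyl)oxy]-5,7,9-triethyl-N-methoxy-N,3-dimethyl-11-phenylundeca-6,8,10-trienamide; 17 1,1-dibromopropane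
Product: 19 (6S,7S,8S,9E,11E,13E)-3,3-dibromo-7-[(tert-butyldimethylsilyl)oxy]-8,10,12-triethyl-6-methyl-14-phenyltetradeca-9,11,13-trien-4-one, via 1,1-dibromopropyllithium 18 (not isolated)
Conditions: 17, LiN(i-Pr)2, THF–Et2O, −100 °C; then 16, −100 → −78 °C; AcOH, −78 °C
Reagents that add atoms: none
Why: Acylation of the lithium carbenoid 18 by the Weinreb amide (the known homologation of Weinreb amides with dihaloalkyllithium reagents) stops at the chelated tetrahedral adduct, so the quench gives the α,α-dibromo ketone with both halogens on C4 and with C3a as its only enolisable carbon.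

Step 12
Reactants: 19 (6S,7S,8S,9E,11E,13E)-3,3-dibromo-7-[(tert-butyldimethylsilyl)oxy]-8,10,12-triethyl-6-methyl-14-phenyltetradeca-9,11,13-trien-4-one
Product: 21 (1S,2S,3S,3aR,5S,6S,8aS)-5-bromo-2-[(tert-butyldimethylsilyl)oxy]-1,5,6,8-tetraethyl-3-methyl-6-[(E)-2-phenylethenyl]-2,3,3a,5,6,8a-hexahydroazulen-4(1H)-one, via bromo-oxyallyl cation 20 (not isolated)
Conditions: Et3N, (CF3)2CHOH–CH2Cl2 (0.01 M), 0 °C → rt
Reagents that add atoms: none
Why: Triethylamine enolises C3a and loss of bromide from C4 in the ionising alcohol gives bromo-oxyallyl cation 20, which adds across the tethered C5=C6–C7=C7a diene in an intramolecular (4+3) cycloaddition of the kind known for oxyallyl cations made from α-halo ketones (bonds C3a–C7a and C4–C5); allylic 1,3-strain at C1 and at C3 turns one face of the diene and of the cation toward each other so that ring B closes trans-fused with both alkyl groups pseudo-equatorial, and the extended transition state, with the C4 ethyl group syn to oxygen and the slimmer bromine over the diene, should place bromine on the β face at C4 and the styryl group on the β face at C5.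

Step 13
Reactants: 21 (1S,2S,3S,3aR,5S,6S,8aS)-5-bromo-2-[(tert-butyldimethylsilyl)oxy]-1,5,6,8-tetraethyl-3-methyl-6-[(E)-2-phenylethenyl]-2,3,3a,5,6,8a-hexahydroazulen-4(1H)-one
Product: 23 2-(trimethylsilyl)ethyl (1S,2S,3S,3aR,4R,5S,7aR)-2-[(tert-butyldimethylsilyl)oxy]-1,4,5,7-tetraethyl-3-methyl-5-[(E)-2-phenylethenyl]-2,3,3a,4,5,7a-hexahydro-1H-indene-4-carboxylate, via cyclopropanone 22 (not isolated)
Conditions: Me3SiCH2CH2OH, NaH, THF, 0 °C → rt
Reagents that add atoms: 2-(trimethylsilyl)ethanol, OCC[Si](C)(C)C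
Why: The alkoxide removes the only α-hydrogen, at C3a (C4 bears none); the trans ring fusion holds the cycloheptenone in a chair whose C4–Br bond is axial and parallel to the enolate π system while the C3a–C8 ring bond is gauche to it, so the enolate carbon displaces bromide from the rear to give cyclopropanone 22, which the alkoxide opens at C8 with cleavage of the C8–C3a bond and protonation of C3a. The closest known reaction type is the Favorskii rearrangement of 2-halocycloalkanones through a cyclopropanone, the classical ring contraction to cycloalkanecarboxylates. Ring A is closed by a 3-exo-tet attack of C3a on C4, which creates the six-membered carbocycle together with the three-membered ring that is then opened. C4 is set by inversion at the carbon that loses the β-bromide, which leaves C8 on the β face, and C3a is set by the necessarily cis-fused three-membered ring, which holds C8 β on C3a so that the proton replacing it with retention becomes the β-hydrogen of the trans-fused hydrindane. The step needs the cyclopropanone to open toward C3a and not toward C4, both being fully substituted: C3a is the carbon common to three rings, its bond to C8 is the more compressed one (cis to the C3 methyl group and syn to the C2 silyloxy group) and the C2 oxygen exerts an inductive pull, while C4 is flanked by the quaternary C5. An aprotic solvent keeps the closure concerted, and a cis-fused C3a epimer of 21 would converge on the same enolate.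

Step 14
Reactants: 23 2-(trimethylsilyl)ethyl (1S,2S,3S,3aR,4R,5S,7aR)-2-[(tert-butyldimethylsilyl)oxy]-1,4,5,7-tetraethyl-3-methyl-5-[(E)-2-phenylethenyl]-2,3,3a,4,5,7a-hexahydro-1H-indene-4-carboxylate
Product: 24 (1S,2S,3S,3aR,4R,5S,7aR)-1,4,5,7-tetraethyl-2-hydroxy-3-methyl-5-[(E)-2-phenylethenyl]-2,3,3a,4,5,7a-hexahydro-1H-indene-4-carboxylic acid
Conditions: Bu4NF, THF, 50 °C; then aq. HCl (pH 3), 0 °C
Reagents that add atoms: none
Why: Fluoride attacks silicon and not the hindered acyl carbon, so the 2-(trimethylsilyl)ethyl ester fragments to the carboxylate with loss of ethene and the silyl ether is cleaved in the same operation (fluoride-induced desilylation), the β-hydroxyl at C2 being trans to the C4 side of ring B and unable to lactonise.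

Step 15
Reactants: 24 (1S,2S,3S,3aR,4R,5S,7aR)-1,4,5,7-tetraethyl-2-hydroxy-3-methyl-5-[(E)-2-phenylethenyl]-2,3,3a,4,5,7a-hexahydro-1H-indene-4-carboxylic acid
Product: 25 (1S,3S,3aR,4R,5S,7aR)-1,4,5,7-tetraethyl-3-methyl-2-oxo-5-[(E)-2-phenylethenyl]-2,3,3a,4,5,7a-hexahydro-1H-indene-4-carboxylic acid
Conditions: Dess–Martin periodinane, CH2Cl2, 0 °C → rt
Reagents that add atoms: none
Why: Dess–Martin oxidation of the secondary alcohol gives the C2 ketone without base, and C1 and C3 already hold the thermodynamically preferred configurations (each alkyl group trans to the neighbouring ring-A bond), so no equilibration is needed.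

Compound list
1 | (R)-4-benzyloxazolidin-2-one | O=C1OC[C@@H](Cc2ccccc2)N1 | starting material
2 | butanoyl chloride | CCCC(Cl)=O | starting material
3 | (R)-4-benzyl-3-butanoyloxazolidin-2-one | O=C1OC[C@@H](Cc2ccccc2)N1C(=O)CCC | intermediate
4 | (S)-4-methyldihydrofuran-2(3H)-one | C[C@@H]1COC(=O)C1 | starting material
5 | (S)-4-hydroxy-N-methoxy-N,3-dimethylbutanamide | OC[C@@H](C)CC(=O)N(C)OC | intermediate
6 | (S)-N-methoxy-N,3-dimethyl-4-oxobutanamide | O=C[C@@H](C)CC(=O)N(C)OC | intermediate
7 | (Z)-dibutylboron enolate of 3 (formed in the flask) | CC/C=C(\OB(CCCC)CCCC)N1[C@H](Cc2ccccc2)COC1=O | intermediate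
8 | (R)-4-benzyl-3-[(2R,3S,4S)-2-ethyl-3-hydroxy-6-[methoxy(methyl)amino]-4-methyl-6-oxohexanoyl]oxazolidin-2-one | O=C1OC[C@@H](Cc2ccccc2)N1C(=O)[C@H](CC)[C@@H](O)[C@@H](C)CC(=O)N(C)OC | intermediate
9 | (R)-4-benzyl-3-[(2R,3S,4S)-3-[(tert-butyldimethylsilyl)oxy]-2-ethyl-6-[methoxy(methyl)amino]-4-methyl-6-oxohexanoyl]oxazolidin-2-one | O=C1OC[C@@H](Cc2ccccc2)N1C(=O)[C@H](CC)[C@@H](O[Si](C)(C)C(C)(C)C)[C@@H](C)CC(=O)N(C)OC | intermediate
10 | (3S,4S,5S)-4-[(tert-butyldimethylsilyl)oxy]-5-(hydroxymethyl)-N-methoxy-N,3-dimethylheptanamide | OC[C@H](CC)[C@@H](O[Si](C)(C)C(C)(C)C)[C@@H](C)CC(=O)N(C)OC | intermediate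
11 | (3S,4S,5R)-4-[(tert-butyldimethylsilyl)oxy]-5-formyl-N-methoxy-N,3-dimethylheptanamide | O=C[C@H](CC)[C@@H](O[Si](C)(C)C(C)(C)C)[C@@H](C)CC(=O)N(C)OC | intermediate
12 | 2-(triphenyl-λ5-phosphanylidene)butanal | CCC(C=O)=P(c1ccccc1)(c1ccccc1)c1ccccc1 | starting material
13 | (3S,4S,5S,6E)-4-[(tert-butyldimethylsilyl)oxy]-5,7-diethyl-N-methoxy-N,3-dimethyl-8-oxooct-6-enamide | O=C/C(CC)=C/[C@H](CC)[C@@H](O[Si](C)(C)C(C)(C)C)[C@@H](C)CC(=O)N(C)OC | intermediate
14 | (3S,4S,5S,6E,8E)-4-[(tert-butyldimethylsilyl)oxy]-5,7,9-triethyl-N-methoxy-N,3-dimethyl-10-oxodeca-6,8-dienamide | O=C/C(CC)=C/C(CC)=C/[C@H](CC)[C@@H](O[Si](C)(C)C(C)(C)C)[C@@H](C)CC(=O)N(C)OC | intermediate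
15 | diethyl benzylphosphonate | CCOP(=O)(Cc1ccccc1)OCC | starting material
16 | (3S,4S,5S,6E,8E,10E)-4-[(tert-butyldimethylsilyl)oxy]-5,7,9-triethyl-N-methoxy-N,3-dimethyl-11-phenylundeca-6,8,10-trienamide | CON(C)C(=O)C[C@H](C)[C@H](O[Si](C)(C)C(C)(C)C)[C@@H](CC)/C=C(CC)/C=C(CC)/C=C/c1ccccc1 | intermediate
17 | 1,1-dibromopropane | CCC(Br)Br | starting material
18 | 1,1-dibromopropyllithium (formed in the flask) | [Li]C(Br)(Br)CC | intermediate
19 | (6S,7S,8S,9E,11E,13E)-3,3-dibromo-7-[(tert-butyldimethylsilyl)oxy]-8,10,12-triethyl-6-methyl-14-phenyltetradeca-9,11,13-trien-4-one | CCC(Br)(Br)C(=O)C[C@H](C)[C@H](O[Si](C)(C)C(C)(C)C)[C@@H](CC)/C=C(CC)/C=C(CC)/C=C/c1ccccc1 | intermediate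
20 | bromo-oxyallyl cation from 19 by loss of HBr, zwitterion with the ethyl group syn to oxygen (formed in the flask) | CC/C(Br)=C(\[O-])[CH+][C@H](C)[C@H](O[Si](C)(C)C(C)(C)C)[C@@H](CC)/C=C(CC)/C=C(CC)/C=C/c1ccccc1 | intermediate
21 | (1S,2S,3S,3aR,5S,6S,8aS)-5-bromo-2-[(tert-butyldimethylsilyl)oxy]-1,5,6,8-tetraethyl-3-methyl-6-[(E)-2-phenylethenyl]-2,3,3a,5,6,8a-hexahydroazulen-4(1H)-one (target numbering: carbonyl C8 between C3a and C4, β-bromide on C4, trans ring fusion) | CCC1=C[C@@](/C=C/c2ccccc2)(CC)[C@](CC)(Br)C(=O)[C@@H]2[C@@H]1[C@H](CC)[C@@H](O[Si](C)(C)C(C)(C)C)[C@H]2C | intermediate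
22 | cyclopropanone from 21: C3a bonded to C4, bromide lost, three-membered ketone C3a–C8–C4 on the β face (formed in the flask) | CCC1=C[C@@](/C=C/c2ccccc2)(CC)[C@]3(CC)C(=O)[C@]32[C@@H]1[C@H](CC)[C@@H](O[Si](C)(C)C(C)(C)C)[C@H]2C | intermediate
23 | 2-(trimethylsilyl)ethyl (1S,2S,3S,3aR,4R,5S,7aR)-2-[(tert-butyldimethylsilyl)oxy]-1,4,5,7-tetraethyl-3-methyl-5-[(E)-2-phenylethenyl]-2,3,3a,4,5,7a-hexahydro-1H-indene-4-carboxylate | CCC1=C[C@@](/C=C/c2ccccc2)(CC)[C@](CC)(C(=O)OCC[Si](C)(C)C)[C@@H]2[C@@H]1[C@H](CC)[C@@H](O[Si](C)(C)C(C)(C)C)[C@H]2C | intermediate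
24 | (1S,2S,3S,3aR,4R,5S,7aR)-1,4,5,7-tetraethyl-2-hydroxy-3-methyl-5-[(E)-2-phenylethenyl]-2,3,3a,4,5,7a-hexahydro-1H-indene-4-carboxylic acid | CCC1=C[C@@](/C=C/c2ccccc2)(CC)[C@](CC)(C(=O)O)[C@@H]2[C@@H]1[C@H](CC)[C@@H](O)[C@H]2C | intermediate
25 | (1S,3S,3aR,4R,5S,7aR)-1,4,5,7-tetraethyl-3-methyl-2-oxo-5-[(E)-2-phenylethenyl]-2,3,3a,4,5,7a-hexahydro-1H-indene-4-carboxylic acid | CCC1=C[C@@](/C=C/c2ccccc2)(CC)[C@](CC)(C(=O)O)[C@@H]2[C@@H]1[C@H](CC)C(=O)[C@H]2C | target

Total step count: 15. Longest linear sequence: 14 steps (steps 2 to 15, from 4).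

Steps most likely to fail

1. Step 13. The cyclopropanone may open at its other, equally substituted bond, which would leave the ester on the ring-fusion carbon, or HBr may be lost into the C4 ethyl group before the enolate closes. The fallback makes ring A by a [4+2] cycloaddition instead of by contraction; it sets out from 3 and comes back at 24. Commercial methyl (S)-3-hydroxy-2-methylpropanoate is silylated (Et3SiCl, imidazole) to methyl (S)-2-methyl-3-(triethylsilyloxy)propanoate F1 and reduced with i-Bu2AlH at −78 °C to (S)-2-methyl-3-(triethylsilyloxy)propanal F2. The aldol reaction of 3 with F2 under the conditions of step 4 should give aldol adduct F3. The operations of steps 5 to 10 (silylation, NaBH4, Dess–Martin oxidation, two Wittig reactions with 12, olefination with 15) should then lead through bis-silyl ether F4, primary alcohol F5, aldehyde F6, enal F7 and dienal F8 to triene F9. Pyridinium p-toluenesulfonate in methanol removes the primary triethylsilyl group to give alcohol F10, Dess–Martin oxidation gives aldehyde F11, and a Wittig reaction with 12 gives tetraenal F12. On warming in toluene its (E)-enal should add to the diene (intramolecular Diels–Alder reaction, steered by the same allylic stereocenters, the (E)-dienophile placing H3a and the formyl group cis) to give bicyclic aldehyde F13. Pinnick oxidation (NaClO2, NaH2PO4, 2-methylbut-2-ene) should give acid F14, and Bu4NF then frees the C2 hydroxyl to give 24.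

2. Step 12. Closure of the second bond, between two fully substituted carbons, may be slower than capture of the intermediate allyl cation by the enolate oxygen or by the alcohol, or the cation may react through the compact arrangement and deliver bromine to the α face. The fallback changes the reactive species; it sets out from 19 and comes back at 21. i-Pr3SiOTf and Et3N convert 19 into the (Z)-triisopropylsilyl enol ether F15. AgBF4 in CH2Cl2 at −78 °C then abstracts bromide to give the O-silylated bromo-oxyallyl cation, which cannot close through oxygen and meets no nucleophilic solvent. Cycloaddition with loss of the silyl group should give 21.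

3. Step 11. The carbenoid may undergo α-elimination at the temperature the amide needs to react, so that acylation stays incomplete. The fallback makes the C8–C4 bond by addition to an aldehyde; it sets out from 16 and comes back at 19. i-Bu2AlH at −78 °C reduces the Weinreb amide to (3S,4S,5S,6E,8E,10E)-4-[(tert-butyldimethylsilyl)oxy]-5,7,9-triethyl-3-methyl-11-phenylundeca-6,8,10-trienal F16. This aldehyde should react with 18 at −100 °C far faster than an amide does and give the dibromo carbinol F17 (both carbinol epimers), and Dess–Martin oxidation gives 19.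

Further compounds
F1 | step 13 | methyl (S)-2-methyl-3-(triethylsilyloxy)propanoate | COC(=O)[C@@H](C)CO[Si](CC)(CC)CC
F2 | step 13 | (S)-2-methyl-3-(triethylsilyloxy)propanal | O=C[C@@H](C)CO[Si](CC)(CC)CC
F3 | step 13 | (R)-4-benzyl-3-[(2R,3S,4S)-2-ethyl-3-hydroxy-4-methyl-5-(triethylsilyloxy)pentanoyl]oxazolidin-2-one | O=C1OC[C@@H](Cc2ccccc2)N1C(=O)[C@H](CC)[C@@H](O)[C@@H](C)CO[Si](CC)(CC)CC
F4 | step 13 | tert-butyldimethylsilyl ether of F3 | O=C1OC[C@@H](Cc2ccccc2)N1C(=O)[C@H](CC)[C@@H](O[Si](C)(C)C(C)(C)C)[C@@H](C)CO[Si](CC)(CC)CC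
F5 | step 13 | primary alcohol, the analogue of 10 with CH2OSiEt3 in place of CH2C(O)N(OMe)Me | OC[C@H](CC)[C@@H](O[Si](C)(C)C(C)(C)C)[C@@H](C)CO[Si](CC)(CC)CC
F6 | step 13 | aldehyde, the analogue of 11 with CH2OSiEt3 in place of CH2C(O)N(OMe)Me | O=C[C@H](CC)[C@@H](O[Si](C)(C)C(C)(C)C)[C@@H](C)CO[Si](CC)(CC)CC
F7 | step 13 | (E)-enal, the analogue of 13 with CH2OSiEt3 in place of CH2C(O)N(OMe)Me | O=C/C(CC)=C/[C@H](CC)[C@@H](O[Si](C)(C)C(C)(C)C)[C@@H](C)CO[Si](CC)(CC)CC
F8 | step 13 | (E,E)-dienal, the analogue of 14 with CH2OSiEt3 in place of CH2C(O)N(OMe)Me | O=C/C(CC)=C/C(CC)=C/[C@H](CC)[C@@H](O[Si](C)(C)C(C)(C)C)[C@@H](C)CO[Si](CC)(CC)CC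
F9 | step 13 | all-E triene, the analogue of 16 with CH2OSiEt3 in place of CH2C(O)N(OMe)Me | CC[Si](CC)(CC)OC[C@H](C)[C@H](O[Si](C)(C)C(C)(C)C)[C@@H](CC)/C=C(CC)/C=C(CC)/C=C/c1ccccc1
F10 | step 13 | primary alcohol from F9 by loss of the triethylsilyl group | OC[C@H](C)[C@H](O[Si](C)(C)C(C)(C)C)[C@@H](CC)/C=C(CC)/C=C(CC)/C=C/c1ccccc1
F11 | step 13 | aldehyde from F10 (formyl carbon is C3a) | O=C[C@H](C)[C@H](O[Si](C)(C)C(C)(C)C)[C@@H](CC)/C=C(CC)/C=C(CC)/C=C/c1ccccc1
F12 | step 13 | all-E tetraenal with the (E)-2-ethyl enal as dienophile (C3a=C4, formyl carbon C8) | O=C/C(CC)=C/[C@H](C)[C@H](O[Si](C)(C)C(C)(C)C)[C@@H](CC)/C=C(CC)/C=C(CC)/C=C/c1ccccc1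
F13 | step 13 | bicyclic aldehyde, 23 with CHO in place of the ester group | CCC1=C[C@@](/C=C/c2ccccc2)(CC)[C@](CC)(C=O)[C@@H]2[C@@H]1[C@H](CC)[C@@H](O[Si](C)(C)C(C)(C)C)[C@H]2C
F14 | step 13 | carboxylic acid, the tert-butyldimethylsilyl ether of 24 | CCC1=C[C@@](/C=C/c2ccccc2)(CC)[C@](CC)(C(=O)O)[C@@H]2[C@@H]1[C@H](CC)[C@@H](O[Si](C)(C)C(C)(C)C)[C@H]2C
F15 | step 12 | (Z)-triisopropylsilyl enol ether of 19 | CCC(Br)(Br)/C(O[Si](C(C)C)(C(C)C)C(C)C)=C/[C@H](C)[C@H](O[Si](C)(C)C(C)(C)C)[C@@H](CC)/C=C(CC)/C=C(CC)/C=C/c1ccccc1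
F16 | step 11 | (3S,4S,5S,6E,8E,10E)-4-[(tert-butyldimethylsilyl)oxy]-5,7,9-triethyl-3-methyl-11-phenylundeca-6,8,10-trienal | O=CC[C@H](C)[C@H](O[Si](C)(C)C(C)(C)C)[C@@H](CC)/C=C(CC)/C=C(CC)/C=C/c1ccccc1
F17 | step 11 | (6S,7S,8S,9E,11E,13E)-3,3-dibromo-7-[(tert-butyldimethylsilyl)oxy]-8,10,12-triethyl-6-methyl-14-phenyltetradeca-9,11,13-trien-4-ol, both C4 epimers | CCC(Br)(Br)C(O)C[C@H](C)[C@H](O[Si](C)(C)C(C)(C)C)[C@@H](CC)/C=C(CC)/C=C(CC)/C=C/c1ccccc1
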